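Readings and results are calculated with made-up constants, and the scatter is random.

Rates first.

| flask | starting material | reagent | second substrate | remark | time |
|---|---|---|---|---|---|
| dawn | 26 mM | 52 mM | 130 mM | run made earlier |  |
| summer | 26 mM | 52 mM | 87 mM | run made earlier |  |
| midnight | 26 mM | 52 mM | 200 mM | run made earlier |  |
| autumn | 52 mM | 52 mM | 130 mM | run made earlier |  |
| green | 26 mM | 52.0 mM | 130 mM | a closed flask charged with all of it at once and left for 4.0 h | 4.0 h |
| violet | 26 mM | 52.0 mM | 130 mM | one stirred flow tank at steady state, fed with the mixture as stated, mean residence time 4.0 h |  |
| grey | 26 mM | 52.0 mM | 130 mM | one stirred flow tank at steady state, fed with the mixture as stated, mean residence time 12.0 h |  |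
| blue | 26 mM | 52.0 mM (fed, over 3.20 h) | 130 mM | all but reagent at the start; reagent goes in evenly over 3.20 h, the run ends at 4.0 h | 4.0 h |

| run | time / h | target / % | cross product / % |
|---|---|---|---|
| dawn | 0.200 | 47.2 | 13.4 |
| dawn | 0.333 | 55.5 | 15.9 |
| dawn | 0.417 | 57.7 | 17.5 |
| dawn | 0.667 | 63.0 | 19.6 |
| dawn | 1.00 | 65.6 | 22.9 |
| dawn | 1.50 | 68.5 | 22.9 |
| dawn | 2.50 | 69.6 | 25.3 |
| summer | 0.500 | 63.0 | 13.2 |
| summer | 1.00 | 70.1 | 16.3 |
| summer | 1.33 | 72.2 | 16.6 |
| summer | 2.00 | 76.4 | 17.1 |
| summer | 2.50 | 75.7 | 17.5 |
| summer | 3.00 | 77.7 | 17.6 |
| midnight | 0.250 | 47.1 | 22.3 |
| midnight | 0.417 | 52.3 | 25.1 |
| midnight | 0.667 | 56.8 | 28.3 |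
| midnight | 0.833 | 58.5 | 30.5 |
| midnight | 1.33 | 60.7 | 33.1 |
| midnight | 2.00 | 59.1 | 34.2 |
| midnight | 3.00 | 60.6 | 37.3 |
| autumn | 0.667 | 53.0 | 20.3 |
| autumn | 1.33 | 57.5 | 24.5 |
| autumn | 2.00 | 59.3 | 26.9 |
| autumn | 2.50 | 59.6 | 27.6 |
| autumn | 3.00 | 59.8 | 29.1 |

(scatter of a reading: 0.5 percentage points)

- percentages count the starting material that a species holds: one idle adduct counts as two
- target is meant together with its idle adduct
- the stated concentrations are those of everything mixed, before any reaction; amounts are the same in each set-up
- reactions considered so far: starting material + second substrate -> cross product; second substrate + reagent -> second product; starting material + reagent -> target; starting material + target <-> idle adduct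
- the feed brings no volume worth counting
- the earlier runs were made in a closed, stirred flask
- in an amount of target, one idle adduct counts as one target

- the set-up with the highest share of target in all that became target or cross product, at the outlet or at the end ("none" if the first two lie within 2 percentage points) (green / violet / grey / blue / none)
- share of target in all that became target or cross product, at the outlet or at the end, green
- share of target in all that became target or cross product, at the outlet or at the end, violet
- share of target in all that became target or cross product, at the outlet or at the end, grey
- share of target in all that became target or cross product, at the outlet or at the end, blue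

Starting material has two exits, to target with reagent and to cross product with second substrate. Both rates carry [starting material] as a factor, so their ratio is free of it and follows [reagent]/[second substrate]. I therefore carried the selectivity factor s, the rate constant of the cross reaction over that of the target reaction, and read it from the first dawn reading as cross product over target times [reagent]/[second substrate] as charged: s = 0.114. That reading carries its scatter, and reagent had already begun to fall by then.

The target rate over the cross rate is then [reagent]/(s[second substrate]), which in green opens at 3.52. Spent reagent slows the target rate, and the running ratio falls with it. Dawn, with the same charge as green, had reached a cumulative ratio of 2.75 at its last reading, a factor of 0.781 on the opening value, so I expected about 73.3% for green.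

In blue the target rate opens no higher than the dose of 16.3 mM/h, while cross product formed in dawn at 17.4 mM/h on average up to the first reading; that average was taken while dawn's starting material fell, whereas blue opens with its whole charge, so I held it as a floor for blue's opening cross rate. The ratio in blue thus opens below 0.933, which is itself lower than green's opening value. Since second substrate also takes reagent, I expected blue under 48.3%.

The forecast named green as best, with 73% for green, 59% for violet, 47% for grey and 33% for blue, saying of blue: “In blue, reagent stays low while starting material is present and cross reaction runs regardless”.

    starting material + second substrate → cross product (k = 0.230 /M/min)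
    second substrate + reagent → second product (k = 0.0850 /M/min)
    starting material + reagent → target (k = 2.30 /M/min)
    starting material + target ⇌ idle adduct, settled at all times (K = 230 /M)

The flasks gave 72.8% for green, 58.7% for violet, 45.3% for grey and 26.4% for blue, so green came first and blue lay 6.6 percentage points under the forecast. At green's charge, starting material has a half-life of 0.097 h by the target reaction and 0.39 h by the cross reaction, a ratio of 4.02. Blue has green's charges of starting material and second substrate, so that 0.39 h puts its opening cross rate at 46.6 mM/h, and the dose over that rate is 0.350. Through s, which cancels in this ratio, with second substrate taken at its charge in both flasks, blue's average reagent level comes to 0.134 of green's.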